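The route rests on cutting the O1–C7a bond of the furan ring, the aryl–oxygen bond next to the C7 oxygen on ring B. This traces the benzofuran back to a benzocyclobutenone fused at C3a–C7a with its carbonyl on C7a. The C7 alkoxy group is exploited twice: it steers the aryne [2+2] addition that places the carbonyl, and it makes C7a the better migrating carbon. In one operation the Baeyer–Villiger step forms O1–C7a and turns the four-membered ketone into the five-membered lactone. The precursor is the fully assembled 2-prenyl-3-(ring A propyl)benzocyclobutenone. All three phenols are carried as MOM ethers so that one mild acid step finishes the synthesis.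

Key step: step 11

Abbreviations: MOM = methoxymethyl; ArA = 2,4-bis(methoxymethoxy)-5-(2-methylbut-3-en-2-yl)phenyl (protected ring A); prenyl = 3-methylbut-2-enyl. Ring B atoms carry benzofuran numbers (O1, C2, C3, C3a, C4–C7, C7a) throughout.
Assumption: 1 and 9 are taken as catalogue compounds (1 is also the hydrogenation product of umbelliferone).
The target has no stereocentre and no stereodefined alkene. The only stereocentres on the way (C2 of 21 and 23) are transient and racemic.

Step 1
Reactants: 1 7-hydroxychroman-2-one; 2 prenyl bromide (1-bromo-3-methylbut-2-ene)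
Product: 3 7-(3-methylbut-2-enyloxy)chroman-2-one
Conditions: K2CO3, acetone, reflux
Reagents that add atoms: prenyl bromide (2), CC(C)=CCBr
Why: Williamson ether synthesis, selective because the second phenolic oxygen of ring A is tied up in the lactone, so only the C7 phenoxide can be O-alkylated under mild carbonate conditions that should leave the lactone closed.

Step 2
Reactants: 3 7-(3-methylbut-2-enyloxy)chroman-2-one
Product: 4 2-(3-hydroxypropyl)-5-(3-methylbut-2-enyloxy)phenol
Conditions: LiAlH4, THF, 0 °C → rt; aq. potassium sodium tartrate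
Reagents that add atoms: none
Why: Hydride reduction of the lactone (an aryl ester) releases the phenol and the primary alcohol, so the three-carbon chain of the diarylpropane is unmasked while the allyl aryl ether is inert to LiAlH4.

Step 3
Reactants: 4 2-(3-hydroxypropyl)-5-(3-methylbut-2-enyloxy)phenol
Product: 5 3-[2-(methoxymethoxy)-4-(3-methylbut-2-enyloxy)phenyl]propan-1-ol
Conditions: MOMCl (1.1 equiv), K2CO3, acetone, 0 °C → rt
Reagents that add atoms: chloromethyl methyl ether (MOMCl), COCCl
Why: Chemoselective O-alkylation (MOM protection), since carbonate ionises only the phenol, so the primary alcohol stays free and a bulky donor group is placed next to C3 before the rearrangement.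

Step 4
Reactants: 5 3-[2-(methoxymethoxy)-4-(3-methylbut-2-enyloxy)phenyl]propan-1-ol
Product: 6 3-[4-hydroxy-2-(methoxymethoxy)-5-(2-methylbut-3-en-2-yl)phenyl]propan-1-ol
Conditions: PhNEt2, 200 °C (sealed tube, argon)
Reagents that add atoms: none
Why: Aromatic Claisen rearrangement, whose [3,3]-sigmatropic shift inverts the prenyl unit into the 1,1-dimethylallyl group and should go to C5, because C3 lies between two oxygen substituents and cannot easily take a quaternary carbon, the meta donor OMOM favours the remote ortho position, and the substituted para carbon blocks a productive Cope shift.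

Step 5
Reactants: 6 3-[4-hydroxy-2-(methoxymethoxy)-5-(2-methylbut-3-en-2-yl)phenyl]propan-1-ol
Product: 7 3-(ArA)propan-1-ol, i.e. 3-[2,4-bis(methoxymethoxy)-5-(2-methylbut-3-en-2-yl)phenyl]propan-1-ol
Conditions: MOMCl (1.2 equiv), K2CO3, acetone, rt → 40 °C
Reagents that add atoms: chloromethyl methyl ether (MOMCl), COCCl
Why: Phenoxide-selective MOM protection as in step 3, with the small and very reactive MOMCl able to reach the phenol beside the quaternary carbon while the alcohol remains un-ionised.

Step 6
Reactants: 7 3-(ArA)propan-1-ol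
Product: 8 1-(3-iodopropyl)-2,4-bis(methoxymethoxy)-5-(2-methylbut-3-en-2-yl)benzene
Conditions: I2, PPh3, imidazole, CH2Cl2, 0 °C → rt
Reagents that add atoms: iodine, II
Why: Appel-type iodination, in which the alcohol attacks the iodophosphonium salt and iodide displaces triphenylphosphine oxide by SN2 at the primary carbon, imidazole keeping the medium non-acidic for the MOM ethers.

Step 7
Reactants: 9 3-bromo-5-iodophenol
Product: 10 1-bromo-3-iodo-5-(methoxymethoxy)benzene
Conditions: MOMCl, K2CO3, acetone, rt
Reagents that add atoms: chloromethyl methyl ether (MOMCl), COCCl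
Why: Williamson-type O-alkylation that gives the ring B oxygen the same acid-labile group as ring A while keeping an inductively withdrawing alkoxy substituent for the later metalation and aryne polarisation.

Step 8
Reactants: 10 1-bromo-3-iodo-5-(methoxymethoxy)benzene; 2 prenyl bromide
Product: 13 1-bromo-3-iodo-5-(methoxymethoxy)-2-(3-methylbut-2-enyl)benzene, via aryllithium 11 (not isolated), via arylcopper 12 (not isolated)
Conditions: LiN(i-Pr)2 (1.05 equiv), THF, −78 °C; CuBr·SMe2 (1.0 equiv), −78 °C; 2, −78 → 0 °C
Reagents that add atoms: prenyl bromide (2), CC(C)=CCBr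
Why: Deprotonative lithiation followed by copper-mediated allylic substitution, relying on the C–H between the two halogens being the most acidic ring position and giving an aryllithium that persists at −78 °C, on transmetalation to copper shutting off halide loss, and on the doubly ortho-substituted arylcopper attacking the unhindered CH2 terminus of prenyl bromide (SN2) to give the linear prenyl group.

Step 9
Reactants: 8 1-(3-iodopropyl)-2,4-bis(methoxymethoxy)-5-(2-methylbut-3-en-2-yl)benzene; 13 1-bromo-3-iodo-5-(methoxymethoxy)-2-(3-methylbut-2-enyl)benzene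
Product: 15 1-bromo-5-(methoxymethoxy)-2-(3-methylbut-2-enyl)-3-[3-(ArA)propyl]benzene, via alkylzinc iodide 14 (not isolated)
Conditions: 8, Zn dust (activated), LiCl, THF, 40 °C, solution decanted from Zn; then 13, PdCl2(dppf) (3 mol %), THF, rt → 40 °C
Reagents that add atoms: none
Why: Negishi sp3–sp2 cross-coupling, in which zinc inserts into the primary C–I bond without touching MOM ethers or the vinyl group, zerovalent palladium formed from PdCl2(dppf) adds to the C–I bond of 13 much faster than to its C–Br bond near room temperature, and the wide-bite-angle ligand favours reductive elimination over β-hydride elimination.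

Step 10
Reactants: 15 1-bromo-5-(methoxymethoxy)-2-(3-methylbut-2-enyl)-3-[3-(ArA)propyl]benzene; 16 ketene diethyl acetal (1,1-diethoxyethene)
Product: 20 5-(methoxymethoxy)-2-(3-methylbut-2-enyl)-3-[3-(ArA)propyl]bicyclo[4.2.0]octa-1,3,5-trien-7-one (benzocyclobutenone; carbonyl on C7a), via aryllithium 17 (not isolated), via aryne 18 (not isolated), via diethyl ketal 19 (not isolated)
Conditions: 16 (5 equiv), lithium 2,2,6,6-tetramethylpiperidide (LiTMP, 2.5 equiv, from the amine and n-BuLi) added to 15 + 16, THF, −78 → 0 °C; crude 19: 1 M aq. HCl, THF, rt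
Reagents that add atoms: ketene diethyl acetal (16), C=C(OCC)OCC; water, O
Why: Aryne [2+2] cycloaddition followed by acetal hydrolysis, in which the C–H flanked by bromine and OMOM is the most acidic site of 15, loss of LiBr from 17 on warming gives the 3-alkoxyaryne 18, the nucleophilic CH2 of the ketene acetal attacks its inductively polarised triple bond at the carbon remote from oxygen (future C3a) so that the acetal carbon ends on C7a, and dilute acid at room temperature should free the ketone faster than it cleaves aryl MOM ethers.

Step 11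
Reactants: 20 5-(methoxymethoxy)-2-(3-methylbut-2-enyl)-3-[3-(ArA)propyl]bicyclo[4.2.0]octa-1,3,5-trien-7-one
Product: 22 7-(methoxymethoxy)-4-(3-methylbut-2-enyl)-5-[3-(ArA)propyl]benzofuran-2(3H)-one, via perhydrate 21 (not isolated)
Conditions: 30% aq. H2O2 (2 equiv), CF3CH2OH, 0 °C → rt
Reagents that add atoms: hydrogen peroxide, OO
Why: Baeyer–Villiger oxidation: H2O2 adds to the strained, strongly electrophilic four-membered carbonyl (angle strain falls on going from sp2 to sp3) to give the Criegee-type perhydrate 21, and the hydrogen-bond network of trifluoroethanol turns the distal OH into a leaving group so that a 1,2-shift to oxygen follows. The closest known reaction type is the peroxide ring expansion of cyclobutanones and benzocyclobutenones to five-membered lactones, and the sense of migration mirrors the conversion of 1-indanones into dihydrocoumarins. No ring is closed by cyclisation; the ring fused at C3a–C7a grows from four to five atoms by insertion of O1 between C7a and C2, and no stereocentre is formed. The regioselectivity needed is migration of C7a and not of the C3 methylene: C7a is an electron-rich aryl carbon (OMOM ortho at C7, alkyl para at C4) whose π lobes point above and below the ring plane, where the peroxide oxygen sits, whereas the C2–C3 σ bond lies in the nodal plane of ring B, so C3 gains no benzylic assistance and behaves as a plain primary alkyl group. The chemoselectivity needed is ketone over the two alkenes (prenyl and 1,1-dimethylallyl): H2O2 acts as a nucleophile, no peracid is present, and a small excess of oxidant at or below room temperature in trifluoroethanol (not the more activating hexafluoroisopropanol) should leave even the trisubstituted alkene untouched. The MOM ethers meet neither strong acid nor base.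

Step 12
Reactants: 22 7-(methoxymethoxy)-4-(3-methylbut-2-enyl)-5-[3-(ArA)propyl]benzofuran-2(3H)-one
Product: 24 7-(methoxymethoxy)-4-(3-methylbut-2-enyl)-5-[3-(ArA)propyl]benzofuran, via lactol 23 (not isolated)
Conditions: i-Bu2AlH (1.1 equiv), CH2Cl2, −78 °C; aq. potassium sodium tartrate; crude 23: p-TsOH·H2O (5 mol %), toluene, rt
Reagents that add atoms: none
Why: Partial hydride reduction of the lactone to the lactol (the tetrahedral aluminium alkoxide should hold at −78 °C until work-up) followed by acid-catalysed dehydration, which is driven by formation of the aromatic furan and needs only a trace of acid in a non-nucleophilic solvent, so the MOM ethers stay on.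

Step 13
Reactants: 24 7-(methoxymethoxy)-4-(3-methylbut-2-enyl)-5-[3-(ArA)propyl]benzofuran
Product: 25 4-[3-(7-hydroxy-4-(3-methylbut-2-enyl)benzofuran-5-yl)propyl]-6-(2-methylbut-3-en-2-yl)benzene-1,3-diol (CNP0288359.0)
Conditions: HCl (ca. 1 M, from conc. aq. HCl), MeOH, 40 °C
Reagents that add atoms: none
Why: Acid-catalysed transacetalisation of the three aryl MOM ethers to dimethoxymethane under conditions customary for prenylated phenols, tolerable here because the prenyl group has no ortho hydroxyl to cyclise onto and the monosubstituted alkene of the 1,1-dimethylallyl group is too weakly basic to be protonated by dilute acid.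

Compound list
1 | 7-hydroxychroman-2-one | O=C1CCc2ccc(O)cc2O1 | starting material
2 | prenyl bromide (1-bromo-3-methylbut-2-ene) | CC(C)=CCBr | starting material
3 | 7-(3-methylbut-2-enyloxy)chroman-2-one | CC(C)=CCOc1ccc2c(c1)OC(=O)CC2 | intermediate
4 | 2-(3-hydroxypropyl)-5-(3-methylbut-2-enyloxy)phenol | CC(C)=CCOc1ccc(CCCO)c(O)c1 | intermediate
5 | 3-[2-(methoxymethoxy)-4-(3-methylbut-2-enyloxy)phenyl]propan-1-ol | CC(C)=CCOc1ccc(CCCO)c(OCOC)c1 | intermediate
6 | 3-[4-hydroxy-2-(methoxymethoxy)-5-(2-methylbut-3-en-2-yl)phenyl]propan-1-ol | C=CC(C)(C)c1cc(CCCO)c(OCOC)cc1O | intermediate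
7 | 3-[2,4-bis(methoxymethoxy)-5-(2-methylbut-3-en-2-yl)phenyl]propan-1-ol | C=CC(C)(C)c1cc(CCCO)c(OCOC)cc1OCOC | intermediate
8 | 1-(3-iodopropyl)-2,4-bis(methoxymethoxy)-5-(2-methylbut-3-en-2-yl)benzene | C=CC(C)(C)c1cc(CCCI)c(OCOC)cc1OCOC | intermediate
9 | 3-bromo-5-iodophenol | Oc1cc(Br)cc(I)c1 | starting material
10 | 1-bromo-3-iodo-5-(methoxymethoxy)benzene | COCOc1cc(Br)cc(I)c1 | intermediate
11 | [2-bromo-6-iodo-4-(methoxymethoxy)phenyl]lithium (not isolated) | COCOc1cc(Br)c([Li])c(I)c1 | intermediate
12 | [2-bromo-6-iodo-4-(methoxymethoxy)phenyl]copper (not isolated) | COCOc1cc(Br)c([Cu])c(I)c1 | intermediate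
13 | 1-bromo-3-iodo-5-(methoxymethoxy)-2-(3-methylbut-2-enyl)benzene | COCOc1cc(Br)c(CC=C(C)C)c(I)c1 | intermediate
14 | 3-(ArA)propylzinc iodide (not isolated) | C=CC(C)(C)c1cc(CCC[Zn]I)c(OCOC)cc1OCOC | intermediate
15 | 1-bromo-5-(methoxymethoxy)-2-(3-methylbut-2-enyl)-3-[3-(ArA)propyl]benzene | COCOc1cc(Br)c(CC=C(C)C)c(CCCc2cc(C(C)(C)C=C)c(OCOC)cc2OCOC)c1 | intermediate
16 | ketene diethyl acetal (1,1-diethoxyethene) | C=C(OCC)OCC | starting material
17 | aryllithium from 15, lithium between Br and OMOM (not isolated) | COCOc1cc(CCCc2cc(C(C)(C)C=C)c(OCOC)cc2OCOC)c(CC=C(C)C)c(Br)c1[Li] | intermediate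
18 | 3-(methoxymethoxy)aryne, triple bond between future C3a and C7a (not isolated) | COCOC1=CC(CCCc2cc(C(C)(C)C=C)c(OCOC)cc2OCOC)=C(CC=C(C)C)C#C1 | intermediate
19 | 7,7-diethoxy-5-(methoxymethoxy)-2-(3-methylbut-2-enyl)-3-[3-(ArA)propyl]bicyclo[4.2.0]octa-1,3,5-triene (not isolated) | CCOC1(OCC)Cc2c(CC=C(C)C)c(CCCc3cc(C(C)(C)C=C)c(OCOC)cc3OCOC)cc(OCOC)c21 | intermediate
20 | 5-(methoxymethoxy)-2-(3-methylbut-2-enyl)-3-[3-(ArA)propyl]bicyclo[4.2.0]octa-1,3,5-trien-7-one | O=C1Cc2c(CC=C(C)C)c(CCCc3cc(C(C)(C)C=C)c(OCOC)cc3OCOC)cc(OCOC)c21 | intermediate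
21 | 7-hydroperoxy-7-hydroxy adduct of 20 (racemic, not isolated) | OOC1(O)Cc2c(CC=C(C)C)c(CCCc3cc(C(C)(C)C=C)c(OCOC)cc3OCOC)cc(OCOC)c21 | intermediate
22 | 7-(methoxymethoxy)-4-(3-methylbut-2-enyl)-5-[3-(ArA)propyl]benzofuran-2(3H)-one | O=C1Cc2c(CC=C(C)C)c(CCCc3cc(C(C)(C)C=C)c(OCOC)cc3OCOC)cc(OCOC)c2O1 | intermediate
23 | 7-(methoxymethoxy)-4-(3-methylbut-2-enyl)-5-[3-(ArA)propyl]-2,3-dihydrobenzofuran-2-ol (racemic, not isolated) | OC1Cc2c(CC=C(C)C)c(CCCc3cc(C(C)(C)C=C)c(OCOC)cc3OCOC)cc(OCOC)c2O1 | intermediate
24 | 7-(methoxymethoxy)-4-(3-methylbut-2-enyl)-5-[3-(ArA)propyl]benzofuran | COCOc1cc(CCCc2cc(C(C)(C)C=C)c(OCOC)cc2OCOC)c(CC=C(C)C)c2ccoc12 | intermediate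
25 | 4-[3-(7-hydroxy-4-(3-methylbut-2-enyl)benzofuran-5-yl)propyl]-6-(2-methylbut-3-en-2-yl)benzene-1,3-diol | C=CC(C)(C)c1cc(CCCc2cc(O)c3occc3c2CC=C(C)C)c(O)cc1O | target

Total step count: 13. Longest linear sequence: 11 (steps 1–6, then 9–13). The ring B branch (steps 7 and 8) joins at step 9.

Steps most likely to fail

1. Step 11. The C3 methylene may migrate in place of C7a, which would insert oxygen on the wrong side of the carbonyl. The activated peroxide may also slowly epoxidise the trisubstituted prenyl alkene or perhydrolyse the aryl lactone.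
   - The fallback brings the oxygen in by borylation–oxidation and the two furan carbons by cross-coupling. It sets out from bromide 15.
   - Lithiation with LiN(i-Pr)2 at −78 °C, where aryllithium 17 persists, with in situ trapping by B(Oi-Pr)3, should give after aqueous work-up [2-bromo-6-(methoxymethoxy)-3-prenyl-4-(3-(ArA)propyl)phenyl]boronic acid F1.
   - Alkaline H2O2, which leaves unactivated alkenes alone, should convert it into 2-bromo-6-(methoxymethoxy)-3-prenyl-4-[3-(ArA)propyl]phenol F2.
   - Suzuki–Miyaura coupling with (E)-2-ethoxyvinylboronic acid pinacol ester (Pd(OAc)2, SPhos, K3PO4, aq. dioxane) should give 2-[(E)-2-ethoxyvinyl]-6-(methoxymethoxy)-3-prenyl-4-[3-(ArA)propyl]phenol F3.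
   - Catalytic p-TsOH in toluene then closes the phenol onto the enol ether and expels ethanol, and the route is rejoined at benzofuran 24.

2. Step 10. While the mixture warms with excess amide base, the amine may add to the aryne. The base may also shift the prenyl double bond into conjugation through the doubly activated CH2, and the acid stage may partly remove MOM groups.
   - The fallback separates metalation from aryne release, so that the aryne forms by halogen–metal exchange with no amide present. It sets out from 15.
   - LiN(i-Pr)2 at −78 °C followed by I2 at the same temperature should give 2-bromo-1-iodo-6-(methoxymethoxy)-3-prenyl-4-[3-(ArA)propyl]benzene F4, which can be purified.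
   - One equivalent of n-BuLi added to F4 and 16 in toluene/THF at −78 °C exchanges iodine selectively to regenerate 17. Warming gives 18 and then ketal 19.
   - The same dilute-acid hydrolysis brings the route back at ketone 20.

3. Step 4. The allyl unit may migrate to C3. The o-(1,1-dimethylallyl)phenol may rearrange further or close onto its own alkene at 200 °C, and the prenyl group may be lost thermally.
   - The fallback needs no sigmatropic step. It sets out from lactone 1.
   - LiAlH4 reduction should give 4-(3-hydroxypropyl)benzene-1,3-diol F5.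
   - MOMCl/K2CO3 in acetone protects both phenols to give 3-[2,4-bis(methoxymethoxy)phenyl]propan-1-ol F6.
   - N-bromosuccinimide in MeCN at 0 °C brominates the unhindered, doubly activated C5 (para to one OMOM, ortho to the other) to give 3-[5-bromo-2,4-bis(methoxymethoxy)phenyl]propan-1-ol F7.
   - A branched-selective (γ-selective) Suzuki–Miyaura coupling of F7 with prenylboronic acid pinacol ester (Pd(OAc)2, a bulky biaryl(di-tert-butyl)phosphine, aq. K3PO4, THF) installs the 1,1-dimethylallyl group, and the route is rejoined at alcohol 7.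

Further compounds
F1 | step 11 | [2-bromo-6-(methoxymethoxy)-3-prenyl-4-(3-(ArA)propyl)phenyl]boronic acid | COCOc1cc(CCCc2cc(C(C)(C)C=C)c(OCOC)cc2OCOC)c(CC=C(C)C)c(Br)c1B(O)O
F2 | step 11 | 2-bromo-6-(methoxymethoxy)-3-prenyl-4-[3-(ArA)propyl]phenol | COCOc1cc(CCCc2cc(C(C)(C)C=C)c(OCOC)cc2OCOC)c(CC=C(C)C)c(Br)c1O
F3 | step 11 | 2-[(E)-2-ethoxyvinyl]-6-(methoxymethoxy)-3-prenyl-4-[3-(ArA)propyl]phenol | CCO/C=C/c1c(O)c(OCOC)cc(CCCc2cc(C(C)(C)C=C)c(OCOC)cc2OCOC)c1CC=C(C)C
F4 | step 10 | 2-bromo-1-iodo-6-(methoxymethoxy)-3-prenyl-4-[3-(ArA)propyl]benzene | COCOc1cc(CCCc2cc(C(C)(C)C=C)c(OCOC)cc2OCOC)c(CC=C(C)C)c(Br)c1I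
F5 | step 4 | 4-(3-hydroxypropyl)benzene-1,3-diol | OCCCc1ccc(O)cc1O
F6 | step 4 | 3-[2,4-bis(methoxymethoxy)phenyl]propan-1-ol | COCOc1ccc(CCCO)c(OCOC)c1
F7 | step 4 | 3-[5-bromo-2,4-bis(methoxymethoxy)phenyl]propan-1-ol | COCOc1cc(OCOC)c(CCCO)cc1Br
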